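## The problem

The target 27 is a genistein-type isoflavone (hydroxyls at C5, C7 and C4') with a prenyl group at C3' of ring B and a (2R)-2-hydroxy-3-methylbut-3-enyl chain (C1''–C4'') at C6 of ring A. The flat ring system is routine to make. The work lies in placing the chain on C6 and not on C8, and in making C2'', the only stereocentre, as one enantiomer. No other stereocentre can relay to C2'', so its configuration must come from a catalyst or reagent; once set it carries no acidic hydrogen and is safe under basic and neutral conditions. The allylic secondary alcohol, the 1,1-disubstituted alkene and the prenyl alkene each lie next to a phenol. They rule out hydrogenolysis, strong Lewis acids and hot protic acid (chroman or dihydrofuran formation, ionisation of the allylic alcohol), and the pyranone ring opens with hot hydroxide. C6 lies between the C5 and C7 oxygens. In a phloroglucinol-derived benzene where these two oxygens carry the same group and the third (the future O1) a different one, that carbon is unique by symmetry, so the C6/C8 question is settled before ring C exists. C2'' sits between the benzylic C1'' and the isopropenyl carbon C3''. An aryl electrophile at C6, a two-carbon vinyl unit and an isopropenyl group can therefore be joined around it in one operation, leaving boron on C2'' as a stereodefined precursor of the hydroxyl.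

## Retrosynthesis

**Unmasking (27 from 26).** No skeletal bond is cut. The three phenols are held as MOM ethers and the C2'' alcohol as a TBS ether in 26, so one mild protic step removes all four. The forward reaction must be acidic enough for aryl acetals but not for the alkenes or the allylic alcohol.

**C3–C1' (26 from 20 and 25).** Cutting the aryl–aryl bond gives 3-iodochromone 20 and ring B boronic ester 25. The neighbouring cut, C4a–C4 with a ring B arylacetyl unit, would require a hindered ring A carbanion to attack an enolisable acyl donor. The Suzuki–Miyaura cut avoids that and keeps ring B out of the linear sequence. 25 is reached in three steps from 2,4-dibromophenol 21 through 22 and 24.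

**Ring C (20 from 14).** The O1–C2 and C2–C3 bonds come from a one-carbon insertion into hydroxyacetophenone 18 through enaminone 19. 18 comes from 17 by loss of the TIPS group, which marks the future O1. The C4a–C4 bond of 17 is made from aryllithium 16, which comes from bromide 15. In 14 the two open ring positions are equivalent (each lies between a MOM ether and the TIPS ether), so bromination has no regiochemical choice. The forward sequence asks for a clean monobromination beside an alkene and for an aryllithium that does not let its neighbouring silyl group migrate.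

**C2''–O (14 from 12).** The alcohol 13, protected as 14, comes from boronic ester 12 by stereoretentive oxidation. This turns the stereochemical problem into the construction of a C–B stereocentre.

**C6–C1'' and C2''–C3'' (12 from 7, 9 and 10).** Both bonds are cut at once: aryl triflate 7, vinyllithium 9 and isopropenylboronic ester 10 combine through borate 11. The stepwise neighbour (prenylation of the ring, then asymmetric oxidation of the prenyl group) needs separate operations for the carbon chain and the stereocentre. Here one catalytic step does both, and all three precursors are achiral and simple. The forward reaction asks for a cationic arylpalladium from a doubly ortho-oxygenated triflate, for the absence of halide, and for the vinyl group of 11 to act as the acceptor.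

**C6–O (7 from 1).** Triflate 7 comes from phenol 6, which is made by metalation of 3 between its two MOM ethers (through 4 and 5) and oxidation. 3 is the TIPS ether of 2, the bis-MOM ether of phloroglucinol 1. The only unselective operation is the statistical bis-protection of 1 at the start.

**Vinyl donor (9 from 8).** Vinyllithium 9 is prepared halide-free from tetravinylstannane 8, not by halogen–lithium exchange of a vinyl halide. Lithium halide would occupy the cationic palladium centre of the key step.

## Roads not taken

**Alternative 1:** Ring A is removed altogether. C7–C8 and C5–C6 are cut, leaving pyranone ester A2 (rings B and C complete) and the chiral lactone A3 (C6, C7, the chain and the stereocentre).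
- Forward step: the 2-methyl group of A2 is deprotonated with a lithium amide base and acylated by the carbonyl of A3. With excess base the C6 carbanion of the new ketone closes onto the ester and ring A aromatises to A1, which needs only one MOM removal.
- Merits: it is the most convergent plan. The ring A oxygens are never protected, the C6/C8 question cannot arise, and the stereocentre arrives in a small fragment.
- Weak points: A3 carries acidic hydrogens on the very carbon that must later be the nucleophile, so proton transfer to the dienolate of A2 competes with acylation. After ring opening the C8 methylene (between the ketone and the vinylogous ester) is far more acidic than C6, so closure needs a polyanion that also carries the free C2'' alkoxide. A2 offers a conjugate acceptor and an acidic C2–H to the base. Neither A2 nor enantiopure A3 is commercial, and each needs its own multistep preparation.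
- Comparison: if the cascade worked, this road would be shorter and would use far fewer protecting groups than the chosen one. The chosen plan is longer, but every step is of a known type, and the risk is not concentrated in one polyanion cascade with no close precedent.

**Alternative 2:** Ring A is built from the 3-alkoxycyclobutenone A5 and the siloxyalkyne A6, which already carries the chain and the stereocentre.
- Forward step: on heating, A5 opens to a vinylketene that adds to A6; 4π opening and 6π closure give phenol A4 with three differently protected oxygens.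
- Merits: the regiochemistry is fixed by the benzannulation, there is no coupling at a hindered carbon, and the conditions are neutral.
- Weak points: the stereocentre of A6 must be made beforehand, and the ester-to-ynolate homologation and silylation add several steps to a hydrolytically fragile intermediate. The three-way oxygen differentiation of A4 is more than the target needs: only the oxygen para to the chain must differ from its two neighbours, which a phloroglucinol derivative offers by symmetry. After A4, the same work remains as after 14 (acyl group, ring C, ring B), so the step count is not lower.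
- Comparison: this road is better in avoiding the hindered triflate. The chosen plan offers cheap achiral starting materials and a catalytic step that forms both C–C bonds and the stereocentre together.

**Alternative 3:** C6–C1'' and C3'–C1''' are cut through two aromatic Claisen shifts, starting from genistein A9.
- Forward step: heating bis-ether A8 moves the allyl group from O5 to C6 (C4a is blocked) and the 1,1-dimethylallyl group from O4' to C3' as a prenyl group, giving A7.
- Merits: rings A–C are bought, two C–C bonds form in one thermal step, and the regiochemistry at C6 is certain. It is the shortest access to the carbon framework.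
- Weak points: A7 carries an allyl group, not the chain. The isopropenyl group and the stereocentre are still missing. Their introduction requires oxidative cleavage of the terminal alkene in the presence of the more electron-rich prenyl alkene, which oxidants attack first, and then an asymmetric addition to an enolisable arylacetaldehyde.
- Comparison: this road is better up to A7 in step count and has no hindered coupling, but it leaves the stereocentre and the alkene chemoselectivity unsolved. The chosen plan forms the stereocentre on a simple arene before any other alkene is present.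

Key step: step 6

Assumption: ligand L is the Mandyphos-type bisphosphine 1,1'-bis[bis(4-methoxy-3,5-dimethylphenyl)phosphino]-2,2'-bis[α-(dimethylamino)benzyl]ferrocene; which of its two enantiomers leads to (R)-12 is to be fixed beforehand on a simple model triflate, and that enantiomer is used.

## Route

Step 1
Reactants: 1 phloroglucinol (benzene-1,3,5-triol)
Product: 2 3,5-bis(methoxymethoxy)phenol
Conditions: MOMCl (2.0 equiv), i-Pr2NEt (2.4 equiv), DMF, 0 °C → rt; chromatography, mono-ether resubmitted
Reagents that add atoms: chloromethyl methyl ether (MOMCl), COCCl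
Why: O-alkylation of a phenol with an α-chloro ether (Williamson type); the three hydroxyls are equivalent, so the bis-ether is the main component of a statistical mixture and is separated from it.

Step 2
Reactants: 2 3,5-bis(methoxymethoxy)phenol
Product: 3 [3,5-bis(methoxymethoxy)phenoxy]tri(propan-2-yl)silane
Conditions: TIPSCl (1.2 equiv), imidazole (2.5 equiv), DMF, rt
Reagents that add atoms: chlorotri(propan-2-yl)silane (TIPSCl), CC(C)[Si](Cl)(C(C)C)C(C)C
Why: Imidazole-promoted silylation of the remaining phenol; the bulky, non-coordinating TIPS group marks the oxygen that becomes O1 and shields its two neighbours from organolithium bases.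

Step 3
Reactants: 3 [3,5-bis(methoxymethoxy)phenoxy]tri(propan-2-yl)silane
Product: 6 2,6-bis(methoxymethoxy)-4-{[tri(propan-2-yl)silyl]oxy}phenol, via aryllithium 4 (not isolated), via dimethyl arylboronate 5 (not isolated)
Conditions: n-BuLi (1.2 equiv), THF, 0 °C; B(OMe)3 (1.5 equiv), −78 °C → rt; AcOH, 30% H2O2, 0 °C → rt
Reagents that add atoms: hydrogen peroxide, OO (trimethyl borate, COB(OC)OC, supplies the boron of 5 only)
Why: Directed ortho-metalation: the carbon between the two MOM ethers is acidified and chelated by both, while the positions next to the TIPS ether have one directing group and are shielded. Borylation and peroxide oxidation of the arylboronate (aryl shift from boron to oxygen) then place the hydroxyl on the future C6.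

Step 4
Reactants: 6 2,6-bis(methoxymethoxy)-4-{[tri(propan-2-yl)silyl]oxy}phenol
Product: 7 2,6-bis(methoxymethoxy)-4-{[tri(propan-2-yl)silyl]oxy}phenyl trifluoromethanesulfonate
Conditions: Tf2O (1.2 equiv), pyridine (3 equiv), CH2Cl2, −20 → 0 °C
Reagents that add atoms: trifluoromethanesulfonic anhydride, O=S(=O)(OS(=O)(=O)C(F)(F)F)C(F)(F)F
Why: O-sulfonylation of the phenol; pyridine keeps the medium basic so the acetals survive, and the product is a symmetric aryl triflate whose C–O carbon is the future C6.

Step 5
Reactants: 8 tetravinylstannane (tetraethenylstannane)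
Product: 9 vinyllithium (ethenyllithium), halide-free, as a titrated THF solution
Conditions: n-BuLi (4.0 equiv), pentane, rt; precipitate filtered under argon, washed with pentane, dissolved in THF
Reagents that add atoms: n-butyllithium, [Li]CCCC
Why: Tin–lithium exchange; vinyllithium precipitates from pentane free of lithium halide, which would otherwise bind the cationic palladium intermediate of step 6 and divert it to direct coupling.

Step 6
Reactants: 7 2,6-bis(methoxymethoxy)-4-{[tri(propan-2-yl)silyl]oxy}phenyl trifluoromethanesulfonate, 9 vinyllithium, 10 isopropenylboronic acid pinacol ester (4,4,5,5-tetramethyl-2-(prop-1-en-2-yl)-1,3,2-dioxaborolane)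
Product: 12 2-[(2R)-1-(2,6-bis(methoxymethoxy)-4-{[tri(propan-2-yl)silyl]oxy}phenyl)-3-methylbut-3-en-2-yl]-4,4,5,5-tetramethyl-1,3,2-dioxaborolane, via lithium vinyl(isopropenyl)borate 11 (not isolated)
Conditions: 10 (1.3 equiv), 9 (1.3 equiv), THF, 0 °C → rt, 30 min; then 7 (1.0 equiv), Pd(OAc)2 (5 mol%), 1,1'-bis[bis(4-methoxy-3,5-dimethylphenyl)phosphino]-2,2'-bis[α-(dimethylamino)benzyl]ferrocene (ligand L, 6 mol%), THF, 60 °C, 16 h
Reagents that add atoms: none
Why: This is a palladium-catalysed enantioselective conjunctive cross-coupling of a bis(alkenyl)borate with an aryl triflate, a known reaction type applied here to a doubly ortho-oxygenated electrophile. Vinyllithium 9 adds to boron of 10 to give the four-coordinate borate 11. Oxidative addition of 7 to zerovalent palladium gives a cationic divalent arylpalladium (triflate does not coordinate), which binds the unsubstituted vinyl group of 11 in preference to the 1,1-disubstituted isopropenyl group. Coordination triggers a 1,2-metallate shift: the isopropenyl group moves from boron to C2'' on the face opposite palladium while palladium bonds to C1'', and reductive elimination joins C1'' to C6 and returns zerovalent palladium. No ring is formed. C2'' is the only new stereocentre; ligand L decides which face of the vinyl group palladium occupies, and because migration is anti to the metal this choice fixes the (R) configuration. The step needs the conjunctive pathway to outrun direct transmetalation of a vinyl or isopropenyl group, which halide-free 9 and the triflate leaving group secure, and it needs the vinyl group to be the acceptor, which its lower substitution secures. The flanking MOM ethers slow oxidative addition and may chelate palladium, hence the raised catalyst loading.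

Step 7
Reactants: 12 2-[(2R)-1-(2,6-bis(methoxymethoxy)-4-{[tri(propan-2-yl)silyl]oxy}phenyl)-3-methylbut-3-en-2-yl]-4,4,5,5-tetramethyl-1,3,2-dioxaborolane
Product: 13 (2R)-1-(2,6-bis(methoxymethoxy)-4-{[tri(propan-2-yl)silyl]oxy}phenyl)-3-methylbut-3-en-2-ol
Conditions: NaBO3·4H2O (5 equiv), THF/H2O 1:1, rt
Reagents that add atoms: sodium perborate tetrahydrate, [Na+].[O-]OB=O.O.O.O.O
Why: Oxidation of a secondary boronic ester: hydroperoxide adds to boron and C2'' migrates from boron to oxygen with retention, so (R)-12 gives (R)-13. The mildly basic perborate spares the aryl TIPS ether.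

Step 8
Reactants: 13 (2R)-1-(2,6-bis(methoxymethoxy)-4-{[tri(propan-2-yl)silyl]oxy}phenyl)-3-methylbut-3-en-2-ol
Product: 14 {[(2R)-1-(2,6-bis(methoxymethoxy)-4-{[tri(propan-2-yl)silyl]oxy}phenyl)-3-methylbut-3-en-2-yl]oxy}(tert-butyl)dimethylsilane
Conditions: TBSCl (1.5 equiv), imidazole (3 equiv), DMF, rt → 40 °C
Reagents that add atoms: tert-butylchlorodimethylsilane (TBSCl), CC(C)(C)[Si](C)(C)Cl
Why: Standard silyl ether formation; the TBS group removes the only acidic hydrogen before the organolithium step and is lost with the MOM ethers in the last step.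

Step 9
Reactants: 14 {[(2R)-1-(2,6-bis(methoxymethoxy)-4-{[tri(propan-2-yl)silyl]oxy}phenyl)-3-methylbut-3-en-2-yl]oxy}(tert-butyl)dimethylsilane
Product: 15 {[(2R)-1-(3-bromo-2,6-bis(methoxymethoxy)-4-{[tri(propan-2-yl)silyl]oxy}phenyl)-3-methylbut-3-en-2-yl]oxy}(tert-butyl)dimethylsilane
Conditions: NBS (1.0 equiv), CH2Cl2, −78 → −30 °C, dark
Reagents that add atoms: N-bromosuccinimide, O=C1CCC(=O)N1Br
Why: Electrophilic aromatic bromination of a 1,3,5-trioxygenated ring; the two open positions are equivalent, so one equivalent should give a single monobromide. The hindered isopropenyl group, deactivated by the allylic oxygen, reacts much more slowly than the arene.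

Step 10
Reactants: 15 {[(2R)-1-(3-bromo-2,6-bis(methoxymethoxy)-4-{[tri(propan-2-yl)silyl]oxy}phenyl)-3-methylbut-3-en-2-yl]oxy}(tert-butyl)dimethylsilane
Product: 17 1-{3-[(2R)-2-{[tert-butyl(dimethyl)silyl]oxy}-3-methylbut-3-en-1-yl]-2,4-bis(methoxymethoxy)-6-{[tri(propan-2-yl)silyl]oxy}phenyl}ethan-1-one, via aryllithium 16 (not isolated)
Conditions: t-BuLi (2.1 equiv), THF, −78 °C, 10 min; MeC(O)N(OMe)Me (2 equiv), −78 → −20 °C; AcOH quench
Reagents that add atoms: N-methoxy-N-methylacetamide, CON(C)C(C)=O (tert-butyllithium, [Li]C(C)(C)C, supplies the lithium of 16 only)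
Why: Bromine–lithium exchange gives 16 at −78 °C, where O-to-C migration of the bulky TIPS group is slow. Acylation with a Weinreb amide stops at the ketone through the chelated tetrahedral adduct.

Step 11
Reactants: 17 1-{3-[(2R)-2-{[tert-butyl(dimethyl)silyl]oxy}-3-methylbut-3-en-1-yl]-2,4-bis(methoxymethoxy)-6-{[tri(propan-2-yl)silyl]oxy}phenyl}ethan-1-one
Product: 18 1-{3-[(2R)-2-{[tert-butyl(dimethyl)silyl]oxy}-3-methylbut-3-en-1-yl]-6-hydroxy-2,4-bis(methoxymethoxy)phenyl}ethan-1-one
Conditions: TBAF (1.1 equiv), AcOH (1.1 equiv), THF, 0 °C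
Reagents that add atoms: none
Why: Fluoride-induced cleavage of the aryl silyl ether is much faster than that of the hindered secondary alkyl TBS ether, because the phenoxide ortho to the acetyl group is the far better leaving group; acetic acid buffers the medium.

Step 12
Reactants: 18 1-{3-[(2R)-2-{[tert-butyl(dimethyl)silyl]oxy}-3-methylbut-3-en-1-yl]-6-hydroxy-2,4-bis(methoxymethoxy)phenyl}ethan-1-one
Product: 20 6-[(2R)-2-{[tert-butyl(dimethyl)silyl]oxy}-3-methylbut-3-en-1-yl]-3-iodo-5,7-bis(methoxymethoxy)-4H-chromen-4-one, via enaminone 19 (not isolated)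
Conditions: Me2NCH(OMe)2 (5 equiv), toluene, 90 °C; evaporation; I2 (1.2 equiv), pyridine (1.5 equiv), CHCl3, 0 °C → rt
Reagents that add atoms: N,N-dimethylformamide dimethyl acetal, COC(OC)N(C)C; iodine, II
Why: Condensation of the methyl ketone with the formamide acetal gives enaminone 19, which supplies C2. Iodine attacks 19 at C3 and the phenol closes onto the iminium carbon with loss of dimethylamine (6-endo addition–elimination); pyridine takes up the acid so the MOM ethers survive.

Step 13
Reactants: 21 2,4-dibromophenol
Product: 22 2,4-dibromo-1-(methoxymethoxy)benzene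
Conditions: MOMCl (1.3 equiv), i-Pr2NEt (1.5 equiv), CH2Cl2, 0 °C → rt
Reagents that add atoms: chloromethyl methyl ether (MOMCl), COCCl
Why: O-alkylation of the phenol; the acetal later directs the halogen–metal exchange and is removed in the final step with the others.

Step 14
Reactants: 22 2,4-dibromo-1-(methoxymethoxy)benzene
Product: 24 4-bromo-1-(methoxymethoxy)-2-(3-methylbut-2-en-1-yl)benzene, via aryllithium 23 (not isolated)
Conditions: n-BuLi (1.0 equiv), Et2O/THF, −78 °C; CuBr·SMe2 (1.0 equiv); prenyl bromide (1.3 equiv), −78 → 0 °C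
Reagents that add atoms: 1-bromo-3-methylbut-2-ene (prenyl bromide), CC(C)=CCBr (n-butyllithium, [Li]CCCC, supplies the lithium of 23 only)
Why: Bromine–lithium exchange is fastest at the bromine ortho to the coordinating, inductively activating MOM ether. Transmetalation to monovalent copper and substitution at the primary carbon of prenyl bromide gives the linear prenyl group.

Step 15
Reactants: 24 4-bromo-1-(methoxymethoxy)-2-(3-methylbut-2-en-1-yl)benzene
Product: 25 2-[4-(methoxymethoxy)-3-(3-methylbut-2-en-1-yl)phenyl]-4,4,5,5-tetramethyl-1,3,2-dioxaborolane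
Conditions: B2pin2 (1.2 equiv), PdCl2(dppf) (3 mol%), KOAc (3 equiv), 1,4-dioxane, 85 °C
Reagents that add atoms: bis(pinacolato)diboron, CC1(C)OB(OC1(C)C)B1OC(C)(C)C(C)(C)O1
Why: Miyaura borylation of the aryl bromide; the weak base acetate suppresses biaryl formation and the prenyl alkene is inert.

Step 16
Reactants: 20 6-[(2R)-2-{[tert-butyl(dimethyl)silyl]oxy}-3-methylbut-3-en-1-yl]-3-iodo-5,7-bis(methoxymethoxy)-4H-chromen-4-one, 25 2-[4-(methoxymethoxy)-3-(3-methylbut-2-en-1-yl)phenyl]-4,4,5,5-tetramethyl-1,3,2-dioxaborolane
Product: 26 6-[(2R)-2-{[tert-butyl(dimethyl)silyl]oxy}-3-methylbut-3-en-1-yl]-5,7-bis(methoxymethoxy)-3-[4-(methoxymethoxy)-3-(3-methylbut-2-en-1-yl)phenyl]-4H-chromen-4-one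
Conditions: PdCl2(dppf) (5 mol%), Na2CO3 (3 equiv), DME/H2O 4:1, 70 °C
Reagents that add atoms: none
Why: Suzuki–Miyaura coupling of a 3-iodochromone with an arylboronic ester, the standard way to form the C3–C1' bond of an isoflavone; carbonate at 70 °C is mild enough for the pyranone ring.

Step 17
Reactants: 26 6-[(2R)-2-{[tert-butyl(dimethyl)silyl]oxy}-3-methylbut-3-en-1-yl]-5,7-bis(methoxymethoxy)-3-[4-(methoxymethoxy)-3-(3-methylbut-2-en-1-yl)phenyl]-4H-chromen-4-one
Product: 27 5,7-dihydroxy-6-[(2R)-2-hydroxy-3-methylbut-3-en-1-yl]-3-[4-hydroxy-3-(3-methylbut-2-en-1-yl)phenyl]-4H-chromen-4-one (CNP0138374.1)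
Conditions: 3 M aq. HCl/MeOH 1:5, rt → 40 °C
Reagents that add atoms: none
Why: Acid-catalysed acetal exchange removes the three MOM groups as dimethoxymethane and methanolysis removes the TBS ether. Dilute acid near room temperature is chosen so that neither alkene is protonated nor the allylic alcohol ionised at a competitive rate.

## Compound list

1 | phloroglucinol (benzene-1,3,5-triol) | Oc1cc(O)cc(O)c1 | starting material
2 | 3,5-bis(methoxymethoxy)phenol | COCOc1cc(O)cc(OCOC)c1 | intermediate
3 | [3,5-bis(methoxymethoxy)phenoxy]tri(propan-2-yl)silane | COCOc1cc(OCOC)cc(O[Si](C(C)C)(C(C)C)C(C)C)c1 | intermediate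
4 | (2,6-bis(methoxymethoxy)-4-{[tri(propan-2-yl)silyl]oxy}phenyl)lithium | [Li]c1c(OCOC)cc(O[Si](C(C)C)(C(C)C)C(C)C)cc1OCOC | intermediate (not isolated)
5 | dimethyl (2,6-bis(methoxymethoxy)-4-{[tri(propan-2-yl)silyl]oxy}phenyl)boronate | COCOc1cc(O[Si](C(C)C)(C(C)C)C(C)C)cc(OCOC)c1B(OC)OC | intermediate (not isolated)
6 | 2,6-bis(methoxymethoxy)-4-{[tri(propan-2-yl)silyl]oxy}phenol | COCOc1cc(O[Si](C(C)C)(C(C)C)C(C)C)cc(OCOC)c1O | intermediate
7 | 2,6-bis(methoxymethoxy)-4-{[tri(propan-2-yl)silyl]oxy}phenyl trifluoromethanesulfonate | COCOc1cc(O[Si](C(C)C)(C(C)C)C(C)C)cc(OCOC)c1OS(=O)(=O)C(F)(F)F | intermediate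
8 | tetravinylstannane | C=C[Sn](C=C)(C=C)C=C | starting material
9 | vinyllithium | [Li]C=C | intermediate
10 | isopropenylboronic acid pinacol ester | C=C(C)B1OC(C)(C)C(C)(C)O1 | starting material
11 | lithium ethenyl(prop-1-en-2-yl)(pinacolato)borate | [Li+].C=C[B-]1(C(C)=C)OC(C)(C)C(C)(C)O1 | intermediate (not isolated)
12 | 2-[(2R)-1-(2,6-bis(methoxymethoxy)-4-{[tri(propan-2-yl)silyl]oxy}phenyl)-3-methylbut-3-en-2-yl]-4,4,5,5-tetramethyl-1,3,2-dioxaborolane | C=C(C)[C@H](B1OC(C)(C)C(C)(C)O1)Cc1c(OCOC)cc(O[Si](C(C)C)(C(C)C)C(C)C)cc1OCOC | intermediate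
13 | (2R)-1-(2,6-bis(methoxymethoxy)-4-{[tri(propan-2-yl)silyl]oxy}phenyl)-3-methylbut-3-en-2-ol | C=C(C)[C@H](O)Cc1c(OCOC)cc(O[Si](C(C)C)(C(C)C)C(C)C)cc1OCOC | intermediate
14 | {[(2R)-1-(2,6-bis(methoxymethoxy)-4-{[tri(propan-2-yl)silyl]oxy}phenyl)-3-methylbut-3-en-2-yl]oxy}(tert-butyl)dimethylsilane | C=C(C)[C@H](O[Si](C)(C)C(C)(C)C)Cc1c(OCOC)cc(O[Si](C(C)C)(C(C)C)C(C)C)cc1OCOC | intermediate
15 | {[(2R)-1-(3-bromo-2,6-bis(methoxymethoxy)-4-{[tri(propan-2-yl)silyl]oxy}phenyl)-3-methylbut-3-en-2-yl]oxy}(tert-butyl)dimethylsilane | C=C(C)[C@H](O[Si](C)(C)C(C)(C)C)Cc1c(OCOC)c(Br)c(O[Si](C(C)C)(C(C)C)C(C)C)cc1OCOC | intermediate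
16 | {3-[(2R)-2-{[tert-butyl(dimethyl)silyl]oxy}-3-methylbut-3-en-1-yl]-2,4-bis(methoxymethoxy)-6-{[tri(propan-2-yl)silyl]oxy}phenyl}lithium | C=C(C)[C@H](O[Si](C)(C)C(C)(C)C)Cc1c(OCOC)c([Li])c(O[Si](C(C)C)(C(C)C)C(C)C)cc1OCOC | intermediate (not isolated)
17 | 1-{3-[(2R)-2-{[tert-butyl(dimethyl)silyl]oxy}-3-methylbut-3-en-1-yl]-2,4-bis(methoxymethoxy)-6-{[tri(propan-2-yl)silyl]oxy}phenyl}ethan-1-one | C=C(C)[C@H](O[Si](C)(C)C(C)(C)C)Cc1c(OCOC)c(C(C)=O)c(O[Si](C(C)C)(C(C)C)C(C)C)cc1OCOC | intermediate
18 | 1-{3-[(2R)-2-{[tert-butyl(dimethyl)silyl]oxy}-3-methylbut-3-en-1-yl]-6-hydroxy-2,4-bis(methoxymethoxy)phenyl}ethan-1-one | C=C(C)[C@H](O[Si](C)(C)C(C)(C)C)Cc1c(OCOC)c(C(C)=O)c(O)cc1OCOC | intermediate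
19 | (2E)-1-{3-[(2R)-2-{[tert-butyl(dimethyl)silyl]oxy}-3-methylbut-3-en-1-yl]-6-hydroxy-2,4-bis(methoxymethoxy)phenyl}-3-(dimethylamino)prop-2-en-1-one | C=C(C)[C@H](O[Si](C)(C)C(C)(C)C)Cc1c(OCOC)c(C(=O)/C=C/N(C)C)c(O)cc1OCOC | intermediate (not isolated)
20 | 6-[(2R)-2-{[tert-butyl(dimethyl)silyl]oxy}-3-methylbut-3-en-1-yl]-3-iodo-5,7-bis(methoxymethoxy)-4H-chromen-4-one | C=C(C)[C@H](O[Si](C)(C)C(C)(C)C)Cc1c(OCOC)cc2occ(I)c(=O)c2c1OCOC | intermediate
21 | 2,4-dibromophenol | Oc1ccc(Br)cc1Br | starting material
22 | 2,4-dibromo-1-(methoxymethoxy)benzene | COCOc1ccc(Br)cc1Br | intermediate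
23 | [5-bromo-2-(methoxymethoxy)phenyl]lithium | COCOc1ccc(Br)cc1[Li] | intermediate (not isolated)
24 | 4-bromo-1-(methoxymethoxy)-2-(3-methylbut-2-en-1-yl)benzene | COCOc1ccc(Br)cc1CC=C(C)C | intermediate
25 | 2-[4-(methoxymethoxy)-3-(3-methylbut-2-en-1-yl)phenyl]-4,4,5,5-tetramethyl-1,3,2-dioxaborolane | COCOc1ccc(B2OC(C)(C)C(C)(C)O2)cc1CC=C(C)C | intermediate
26 | 6-[(2R)-2-{[tert-butyl(dimethyl)silyl]oxy}-3-methylbut-3-en-1-yl]-5,7-bis(methoxymethoxy)-3-[4-(methoxymethoxy)-3-(3-methylbut-2-en-1-yl)phenyl]-4H-chromen-4-one | C=C(C)[C@H](O[Si](C)(C)C(C)(C)C)Cc1c(OCOC)cc2occ(-c3ccc(OCOC)c(CC=C(C)C)c3)c(=O)c2c1OCOC | intermediate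
27 | 5,7-dihydroxy-6-[(2R)-2-hydroxy-3-methylbut-3-en-1-yl]-3-[4-hydroxy-3-(3-methylbut-2-en-1-yl)phenyl]-4H-chromen-4-one | C=C(C)[C@H](O)Cc1c(O)cc2occ(-c3ccc(O)c(CC=C(C)C)c3)c(=O)c2c1O | target

## Step count and least certain steps

Total step count: 17. Longest linear sequence: 13 steps (steps 1–4, 6–12, 16 and 17, from phloroglucinol 1). Steps 5 and 13–15 are side branches.

**Step 6 (key step).**
- What may go wrong: oxidative addition at the electron-rich, doubly ortho-substituted C–O bond may be slow, so borate 11 decomposes or the catalyst leaks into direct transfer of a vinyl or isopropenyl group. Chelation by an ortho MOM oxygen may also distort the chiral pocket and lower the facial selectivity.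
- Fallback: it leaves the route at arene 3 and rejoins at alcohol 13, without palladium. Metalation of 3 as in step 3 (n-BuLi, THF, 0 °C), transmetalation with CuBr·SMe2 and alkylation with prenyl bromide should give [3,5-bis(methoxymethoxy)-4-(3-methylbut-2-en-1-yl)phenoxy]tri(propan-2-yl)silane F1. Shi epoxidation of its trisubstituted alkene (fructose-derived ketone of the enantiomeric series that leads to the (R)-oxirane, KHSO5, buffered aqueous acetonitrile, 0 °C) should give {4-[[(2R)-3,3-dimethyloxiran-2-yl]methyl]-3,5-bis(methoxymethoxy)phenoxy}tri(propan-2-yl)silane F2. Opening of the oxirane by proton abstraction from a methyl group with diethylaluminium 2,2,6,6-tetramethylpiperidide (toluene, 0 °C) should give 13; the C2''–O bond is not touched, so the configuration is kept.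

**Step 10.**
- What may go wrong: in aryllithium 16 the neighbouring TIPS group may migrate from oxygen to carbon, or the hindered carbanion may deprotonate the acetamide, returning the debrominated arene.
- Fallback: it avoids the carbanion and runs from bromide 15 to ketone 17. Stille coupling of 15 with tributyl(1-ethoxyvinyl)stannane (Pd2(dba)3, P(t-Bu)3, CsF, 1,4-dioxane, 90 °C) should give tert-butyl{[(2R)-1-(3-(1-ethoxyethenyl)-2,6-bis(methoxymethoxy)-4-{[tri(propan-2-yl)silyl]oxy}phenyl)-3-methylbut-3-en-2-yl]oxy}dimethylsilane F3. Hydrolysis of the enol ether with oxalic acid on wet silica gel at rt should then give 17.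

**Step 12.**
- What may go wrong: iodine may attack the isopropenyl alkene with participation of the neighbouring MOM oxygen (iodoetherification with loss of the acetal), or acid set free may cleave a MOM ether.
- Fallback: it uses no halogen electrophile and no boronic ester. It leaves at ketone 17 and bromide 24 and rejoins at 26, bypassing steps 11, 12, 15 and 16. Palladium-catalysed α-arylation of 17 with 24 (Pd2(dba)3, XPhos, K3PO4, toluene, 80 °C) should give 1-{3-[(2R)-2-{[tert-butyl(dimethyl)silyl]oxy}-3-methylbut-3-en-1-yl]-2,4-bis(methoxymethoxy)-6-{[tri(propan-2-yl)silyl]oxy}phenyl}-2-[4-(methoxymethoxy)-3-(3-methylbut-2-en-1-yl)phenyl]ethan-1-one F4. Desilylation as in step 11 should give 1-{3-[(2R)-2-{[tert-butyl(dimethyl)silyl]oxy}-3-methylbut-3-en-1-yl]-6-hydroxy-2,4-bis(methoxymethoxy)phenyl}-2-[4-(methoxymethoxy)-3-(3-methylbut-2-en-1-yl)phenyl]ethan-1-one F5. Heating F5 with N,N-dimethylformamide dimethyl acetal (THF, 65 °C) should close ring C to 26.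

**Step 17.**
- What may go wrong: the liberated 7-hydroxyl or 4'-hydroxyl may add to the neighbouring alkene under acid (chroman formation), or the allylic alcohol may ionise, losing configuration or cyclising.
- Fallback: it replaces protic solvolysis by a two-stage sequence from 26 to 27. Silyl-transfer cleavage of the three aryl acetals (TMSOTf, 2,2'-bipyridyl, MeCN, 0 °C → rt, then water) should give 6-[(2R)-2-{[tert-butyl(dimethyl)silyl]oxy}-3-methylbut-3-en-1-yl]-5,7-dihydroxy-3-[4-hydroxy-3-(3-methylbut-2-en-1-yl)phenyl]-4H-chromen-4-one F6. Fluoride (TBAF buffered with AcOH, THF, 0 °C → rt) should then remove the TBS ether to give 27 without a strong acid.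

## Further compounds

F1 | step 6 | [3,5-bis(methoxymethoxy)-4-(3-methylbut-2-en-1-yl)phenoxy]tri(propan-2-yl)silane | CC(C)=CCc1c(OCOC)cc(O[Si](C(C)C)(C(C)C)C(C)C)cc1OCOC
F2 | step 6 | {4-[[(2R)-3,3-dimethyloxiran-2-yl]methyl]-3,5-bis(methoxymethoxy)phenoxy}tri(propan-2-yl)silane | CC1(C)O[C@@H]1Cc1c(OCOC)cc(O[Si](C(C)C)(C(C)C)C(C)C)cc1OCOC
F3 | step 10 | tert-butyl{[(2R)-1-(3-(1-ethoxyethenyl)-2,6-bis(methoxymethoxy)-4-{[tri(propan-2-yl)silyl]oxy}phenyl)-3-methylbut-3-en-2-yl]oxy}dimethylsilane | C=C(C)[C@H](O[Si](C)(C)C(C)(C)C)Cc1c(OCOC)c(C(=C)OCC)c(O[Si](C(C)C)(C(C)C)C(C)C)cc1OCOC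
F4 | step 12 | 1-{3-[(2R)-2-{[tert-butyl(dimethyl)silyl]oxy}-3-methylbut-3-en-1-yl]-2,4-bis(methoxymethoxy)-6-{[tri(propan-2-yl)silyl]oxy}phenyl}-2-[4-(methoxymethoxy)-3-(3-methylbut-2-en-1-yl)phenyl]ethan-1-one | C=C(C)[C@H](O[Si](C)(C)C(C)(C)C)Cc1c(OCOC)c(C(=O)Cc2ccc(OCOC)c(CC=C(C)C)c2)c(O[Si](C(C)C)(C(C)C)C(C)C)cc1OCOC
F5 | step 12 | 1-{3-[(2R)-2-{[tert-butyl(dimethyl)silyl]oxy}-3-methylbut-3-en-1-yl]-6-hydroxy-2,4-bis(methoxymethoxy)phenyl}-2-[4-(methoxymethoxy)-3-(3-methylbut-2-en-1-yl)phenyl]ethan-1-one | C=C(C)[C@H](O[Si](C)(C)C(C)(C)C)Cc1c(OCOC)c(C(=O)Cc2ccc(OCOC)c(CC=C(C)C)c2)c(O)cc1OCOC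
F6 | step 17 | 6-[(2R)-2-{[tert-butyl(dimethyl)silyl]oxy}-3-methylbut-3-en-1-yl]-5,7-dihydroxy-3-[4-hydroxy-3-(3-methylbut-2-en-1-yl)phenyl]-4H-chromen-4-one | C=C(C)[C@H](O[Si](C)(C)C(C)(C)C)Cc1c(O)cc2occ(-c3ccc(O)c(CC=C(C)C)c3)c(=O)c2c1O
A1 | alternative 1 | 5,7-dihydroxy-6-[(2R)-2-hydroxy-3-methylbut-3-en-1-yl]-3-[4-(methoxymethoxy)-3-(3-methylbut-2-en-1-yl)phenyl]-4H-chromen-4-one | C=C(C)[C@H](O)Cc1c(O)cc2occ(-c3ccc(OCOC)c(CC=C(C)C)c3)c(=O)c2c1O
A2 | alternative 1 | methyl 5-[4-(methoxymethoxy)-3-(3-methylbut-2-en-1-yl)phenyl]-2-methyl-4-oxo-4H-pyran-3-carboxylate | COC(=O)c1c(C)occ(-c2ccc(OCOC)c(CC=C(C)C)c2)c1=O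
A3 | alternative 1 | (5R)-5-(prop-1-en-2-yl)oxolan-2-one | C=C(C)[C@H]1CCC(=O)O1
A4 | alternative 2 | 2-[(2R)-2-{[tert-butyl(dimethyl)silyl]oxy}-3-methylbut-3-en-1-yl]-5-[(4-methoxyphenyl)methoxy]-3-{[tri(propan-2-yl)silyl]oxy}phenol | C=C(C)[C@H](O[Si](C)(C)C(C)(C)C)Cc1c(O)cc(OCc2ccc(OC)cc2)cc1O[Si](C(C)C)(C(C)C)C(C)C
A5 | alternative 2 | 3-[(4-methoxyphenyl)methoxy]cyclobut-2-en-1-one | O=C1CC(OCc2ccc(OC)cc2)=C1
A6 | alternative 2 | tert-butyl(dimethyl){[(3R)-2-methyl-6-{[tri(propan-2-yl)silyl]oxy}hex-1-en-5-yn-3-yl]oxy}silane | C=C(C)[C@H](O[Si](C)(C)C(C)(C)C)CC#CO[Si](C(C)C)(C(C)C)C(C)C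
A7 | alternative 3 | 5-hydroxy-3-[4-hydroxy-3-(3-methylbut-2-en-1-yl)phenyl]-7-(methoxymethoxy)-6-(prop-2-en-1-yl)-4H-chromen-4-one | C=CCc1c(OCOC)cc2occ(-c3ccc(O)c(CC=C(C)C)c3)c(=O)c2c1O
A8 | alternative 3 | 7-(methoxymethoxy)-3-{4-[(2-methylbut-3-en-2-yl)oxy]phenyl}-5-(prop-2-en-1-yloxy)-4H-chromen-4-one | C=CCOc1cc(OCOC)cc2occ(-c3ccc(OC(C)(C)C=C)cc3)c(=O)c12
A9 | alternative 3 | genistein (5,7-dihydroxy-3-(4-hydroxyphenyl)-4H-chromen-4-one) | O=c1c(-c2ccc(O)cc2)coc2cc(O)cc(O)c12
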